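**Plan**

- Retrosynthetic cuts, in order: O1–C2 of ring C (oxa-Michael), C4a–C5 of ring A (Claisen), C4–C4a (acylation of a pyrone methyl carbanion), C6–geranyl (palladium allylation), and the cinnamoyl C=C (olefination).
- Enabling feature: in ring A the oxygen-bearing carbons C5, C7 and C8a alternate with C6, C8 and C4a, and C4a carries the C4 carbonyl. The chain C5–C6–C7–C8–C8a–C4a–C4 is thus a folded polyketide, the ring-opened form of a 6-(acylmethyl)-4-hydroxy-2-pyrone (pyrone C2→C5, C3→C6, C4→C7, C5→C8, C6→C8a, side-chain CH2→C4a).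
- Forward: geranyl is placed on pyrone C3, the 6-methyl dianion is acylated with the ring B cinnamoyl amide, and Mg(OMe)2 converts the pyrone into ring A, giving the chalcone.
- Ring C then closes only through the hydroxyl para to geranyl: the two accessible hydroxyls are masked for a time as silyl ethers, the hydroxyl between geranyl and carbonyl is capped as its MOM ether, and desilylation releases the one phenoxide that can cyclise.
- Stereochemistry: the geranyl alkene geometry comes from geraniol and the enone geometry from the olefination. C2 forms as the racemate and the (2S)-ketone is secured by kinetic resolution with a chiral rhodium transfer-hydrogenation catalyst.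

Key step: step 6

Remark: the single stereocentre (C2) is read from the SMILES as S; geranyl denotes (2E)-3,7-dimethylocta-2,6-dien-1-yl, and chalcone positions on the ketone-bearing ring A are primed.

**Route**

Step 1
Reactants: 1 geraniol
Product: 2 geranyl methyl carbonate
Conditions: ClCO2Me, pyridine, CH2Cl2, 0 °C
Reagents that add atoms: methyl chloroformate, COC(=O)Cl
Why: Carbonate formation by O-acylation of the primary allylic alcohol is fast at 0 °C and touches neither trisubstituted alkene, so the (E)-geometry of geraniol is carried over.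

Step 2
Reactants: 3 4-hydroxy-6-methyl-2-pyrone (1.5 equiv); 2 geranyl methyl carbonate
Product: 4 3-geranyl-4-hydroxy-6-methyl-2-pyrone
Conditions: Pd(PPh3)4 (5 mol %), THF, 50 °C
Reagents that add atoms: none
Why: Tsuji–Trost allylation, in which zerovalent palladium ionises the carbonate to a geranyl π-allyl complex and methoxide, the methoxide deprotonates the acidic pyrone, and its only nucleophilic ring carbon (C3, between the two oxygen-bearing carbons) attacks the unsubstituted allyl terminus to give the linear (E)-geranyl C-alkylation product, the excess of pyrone holding back double allylation.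

Step 3
Reactants: 5 syringaldehyde
Product: 6 3,5-dimethoxy-4-(methoxymethoxy)benzaldehyde
Conditions: MOMCl, iPr2NEt, CH2Cl2, 0 °C to rt
Reagents that add atoms: chloromethyl methyl ether (MOMCl), COCCl
Why: Williamson-type etherification of the acidic phenol with the reactive chloromethyl ether gives an acetal that withstands the strong bases of steps 4 to 6 and falls to mild acid at the end.

Step 4
Reactants: 6 3,5-dimethoxy-4-(methoxymethoxy)benzaldehyde; 7 diethyl {2-[methoxy(methyl)amino]-2-oxoethyl}phosphonate
Product: 8 (E)-3-[3,5-dimethoxy-4-(methoxymethoxy)phenyl]-N-methoxy-N-methylprop-2-enamide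
Conditions: NaH, THF, 0 °C to rt
Reagents that add atoms: none
Why: Horner–Wadsworth–Emmons olefination with the amide-stabilised phosphonate gives the (E)-enamide and installs the acyl-transfer group in the same operation.

Step 5
Reactants: 4 3-geranyl-4-hydroxy-6-methyl-2-pyrone; 8 (E)-3-[3,5-dimethoxy-4-(methoxymethoxy)phenyl]-N-methoxy-N-methylprop-2-enamide (0.9 equiv)
Product: 10 6-{(E)-4-[3,5-dimethoxy-4-(methoxymethoxy)phenyl]-2-oxobut-3-enyl}-3-geranyl-4-hydroxy-2-pyrone, via pyrone dianion 9 (not isolated)
Conditions: LiN(iPr)2 (2.3 equiv), THF, −78 °C; then 8, −78 to −20 °C; aq. NH4Cl, then citric acid to pH 4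
Reagents that add atoms: none
Why: Acylation of a hydroxypyrone dianion by a Weinreb amide, in which the second equivalent of base deprotonates the 6-methyl group, this carbanion is the most reactive site and adds to the amide carbonyl instead of the electron-rich β-carbon, the amide transfers its acyl group only once, and C3 is blocked by geranyl.

Step 6
Reactants: 10 6-{(E)-4-[3,5-dimethoxy-4-(methoxymethoxy)phenyl]-2-oxobut-3-enyl}-3-geranyl-4-hydroxy-2-pyrone
Product: 12 3'-geranyl-2',4',6'-trihydroxy-3,5-dimethoxy-4-(methoxymethoxy)chalcone, via methyl triketo ester 11 (not isolated)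
Conditions: Mg(OMe)2 (8 equiv), MeOH, reflux; then poured into ice-cold 1 M HCl (pH 3)
Reagents that add atoms: none
Why: Methoxide, delivered within a magnesium chelate, adds to the lactone carbonyl and opens the pyrone to the enolate of triketo ester 11, whose methylene between the two ketones (the former side-chain CH2, future C4a) attacks the ester carbonyl (former pyrone C2, future C5), expels methoxide and tautomerises to the aromatic triol. The closest known reaction type is the magnesium methoxide recyclisation of 6-(2-oxoalkyl)-4-hydroxy-2-pyrones to acylphloroglucinols, a Dieckmann-type Claisen condensation that mirrors chalcone synthase. Ring A closes in the 6-exo-trig mode at the ester carbonyl. No stereocentre is created. The step needs Claisen over aldol closure and survival of the enone: the aldol alternative would make the geranyl-bearing ester α-carbon quaternary and so cannot aromatise, magnesium chelation holds the chain folded for the Claisen mode, and additions of methoxide or of internal enolates to the electron-rich enone are reversible whereas aromatisation is not. Quenching the magnesium phenoxide cold into acid should release the open chalcone before ring C can close.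

Step 7
Reactants: 12 3'-geranyl-2',4',6'-trihydroxy-3,5-dimethoxy-4-(methoxymethoxy)chalcone
Product: 13 4',6'-bis(tert-butyldimethylsilyloxy)-3'-geranyl-2'-hydroxy-3,5-dimethoxy-4-(methoxymethoxy)chalcone
Conditions: TBSCl (2.2 equiv), imidazole, CH2Cl2, 0 °C
Reagents that add atoms: tert-butyldimethylsilyl chloride (TBSCl), CC(C)(C)[Si](C)(C)Cl
Why: Silyl ether formation under steric control, in which the para hydroxyl and the ortho hydroxyl flanked only by the acyl group are silylated, whereas the hydroxyl wedged between geranyl and the carbonyl stays behind as the hydrogen-bonded phenol, the usual outcome of twofold protection of 2,4,6-trihydroxyacylbenzenes.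

Step 8
Reactants: 13 4',6'-bis(tert-butyldimethylsilyloxy)-3'-geranyl-2'-hydroxy-3,5-dimethoxy-4-(methoxymethoxy)chalcone
Product: 14 4',6'-bis(tert-butyldimethylsilyloxy)-3'-geranyl-3,5-dimethoxy-2',4-bis(methoxymethoxy)chalcone
Conditions: NaH, MOMCl, THF, 0 °C
Reagents that add atoms: chloromethyl methyl ether (MOMCl), COCCl
Why: Williamson etherification of the remaining chelated phenol through its sodium salt, which in the absence of a proton source cannot rest as a cyclised flavanone enolate and is trapped on oxygen by the chloromethyl ether.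

Step 9
Reactants: 14 4',6'-bis(tert-butyldimethylsilyloxy)-3'-geranyl-3,5-dimethoxy-2',4-bis(methoxymethoxy)chalcone
Product: 16 rac-6-geranyl-7-hydroxy-3',5'-dimethoxy-5,4'-bis(methoxymethoxy)flavanone, via desilylated chalcone 15 (not isolated)
Conditions: K2CO3 (0.5 equiv), MeOH, 0 °C to rt; aq. NH4Cl
Reagents that add atoms: none
Why: Carbonate-catalysed methanolysis of the two aryl silyl ethers, both activated by the ortho or para carbonyl, followed by intramolecular oxa-Michael addition (6-endo-trig) of the only free ortho phenoxide, the one para to geranyl, fixes the 6-geranyl constitution, and C2 forms as the racemate because nothing chiral is present.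

Step 10
Reactants: 16 rac-6-geranyl-7-hydroxy-3',5'-dimethoxy-5,4'-bis(methoxymethoxy)flavanone
Product: 17 (2S)-6-geranyl-7-hydroxy-3',5'-dimethoxy-5,4'-bis(methoxymethoxy)flavanone
Conditions: [Cp*RhCl((R,R)-TsDPEN)] (1 mol %; Cp* = C5Me5, TsDPEN = N-tosyl-1,2-diphenylethylenediamine amide), HCO2H/Et3N 5:2, EtOAc, 25–40 °C, stopped just past half conversion
Reagents that add atoms: none
Why: Noyori–Ikariya asymmetric transfer hydrogenation run as a kinetic resolution, in which the (R,R)-catalyst delivers hydride to the ketone face that gives a 4R carbinol, which agrees with the inherent preference for the cis-2,4-flavanol only in the (2R)-ketone, so that enantiomer should be reduced while the (2S)-ketone is recovered with C2 untouched.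

Step 11
Reactants: 17 (2S)-6-geranyl-7-hydroxy-3',5'-dimethoxy-5,4'-bis(methoxymethoxy)flavanone
Product: 18 (2S)-6-geranyl-5,7,4'-trihydroxy-3',5'-dimethoxyflavanone
Conditions: 3 M aq. HCl, MeOH, rt to 40 °C
Reagents that add atoms: none
Why: Acid-catalysed acetal exchange with methanol removes both MOM groups, the one at O5 helped by the neighbouring carbonyl, under conditions mild enough to leave the geranyl alkenes alone and without the base that would open ring C and racemise C2.

**Compound list**

1 | geraniol | OC/C=C(\C)CCC=C(C)C | starting material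
2 | geranyl methyl carbonate | COC(=O)OC/C=C(\C)CCC=C(C)C | intermediate
3 | 4-hydroxy-6-methyl-2-pyrone | Cc1cc(O)cc(=O)o1 | starting material
4 | 3-geranyl-4-hydroxy-6-methyl-2-pyrone | Cc1cc(O)c(C/C=C(\C)CCC=C(C)C)c(=O)o1 | intermediate
5 | syringaldehyde (4-hydroxy-3,5-dimethoxybenzaldehyde) | COc1cc(C=O)cc(OC)c1O | starting material
6 | 3,5-dimethoxy-4-(methoxymethoxy)benzaldehyde | COCOc1c(OC)cc(C=O)cc1OC | intermediate
7 | diethyl {2-[methoxy(methyl)amino]-2-oxoethyl}phosphonate | CCOP(=O)(CC(=O)N(C)OC)OCC | starting material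
8 | (E)-3-[3,5-dimethoxy-4-(methoxymethoxy)phenyl]-N-methoxy-N-methylprop-2-enamide | CON(C)C(=O)/C=C/c1cc(OC)c(OCOC)c(OC)c1 | intermediate
9 | dilithium dianion of 4 (4-oxide, 6-methylene carbanion) | [Li+].[Li+].[CH2-]c1cc([O-])c(C/C=C(\C)CCC=C(C)C)c(=O)o1 | intermediate
10 | 6-{(E)-4-[3,5-dimethoxy-4-(methoxymethoxy)phenyl]-2-oxobut-3-enyl}-3-geranyl-4-hydroxy-2-pyrone | O=c1oc(CC(=O)/C=C/c2cc(OC)c(OCOC)c(OC)c2)cc(O)c1C/C=C(\C)CCC=C(C)C | intermediate
11 | methyl (E)-2-geranyl-9-[3,5-dimethoxy-4-(methoxymethoxy)phenyl]-3,5,7-trioxonon-8-enoate (present as its magnesium enolate) | COC(=O)C(C/C=C(\C)CCC=C(C)C)C(=O)CC(=O)CC(=O)/C=C/c1cc(OC)c(OCOC)c(OC)c1 | intermediate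
12 | 3'-geranyl-2',4',6'-trihydroxy-3,5-dimethoxy-4-(methoxymethoxy)chalcone | O=C(/C=C/c1cc(OC)c(OCOC)c(OC)c1)c1c(O)cc(O)c(C/C=C(\C)CCC=C(C)C)c1O | intermediate
13 | 4',6'-bis(tert-butyldimethylsilyloxy)-3'-geranyl-2'-hydroxy-3,5-dimethoxy-4-(methoxymethoxy)chalcone | O=C(/C=C/c1cc(OC)c(OCOC)c(OC)c1)c1c(O[Si](C)(C)C(C)(C)C)cc(O[Si](C)(C)C(C)(C)C)c(C/C=C(\C)CCC=C(C)C)c1O | intermediate
14 | 4',6'-bis(tert-butyldimethylsilyloxy)-3'-geranyl-3,5-dimethoxy-2',4-bis(methoxymethoxy)chalcone | O=C(/C=C/c1cc(OC)c(OCOC)c(OC)c1)c1c(O[Si](C)(C)C(C)(C)C)cc(O[Si](C)(C)C(C)(C)C)c(C/C=C(\C)CCC=C(C)C)c1OCOC | intermediate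
15 | 3'-geranyl-4',6'-dihydroxy-3,5-dimethoxy-2',4-bis(methoxymethoxy)chalcone | O=C(/C=C/c1cc(OC)c(OCOC)c(OC)c1)c1c(O)cc(O)c(C/C=C(\C)CCC=C(C)C)c1OCOC | intermediate
16 | rac-6-geranyl-7-hydroxy-3',5'-dimethoxy-5,4'-bis(methoxymethoxy)flavanone | COc1cc(C2CC(=O)c3c(cc(O)c(C/C=C(\C)CCC=C(C)C)c3OCOC)O2)cc(OC)c1OCOC | intermediate
17 | (2S)-6-geranyl-7-hydroxy-3',5'-dimethoxy-5,4'-bis(methoxymethoxy)flavanone | COc1cc([C@@H]2CC(=O)c3c(cc(O)c(C/C=C(\C)CCC=C(C)C)c3OCOC)O2)cc(OC)c1OCOC | intermediate
18 | (2S)-6-geranyl-5,7,4'-trihydroxy-3',5'-dimethoxyflavanone | COc1cc([C@@H]2CC(=O)c3c(cc(O)c(C/C=C(\C)CCC=C(C)C)c3O)O2)cc(OC)c1O | target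

**Step count and risks**

Total step count: 11. Longest linear sequence: 9 steps (steps 1, 2 and 5 to 11 from geraniol; equally steps 3, 4 and 5 to 11 from syringaldehyde).

Steps most likely to fail:

Step 6. The enone of the side chain may be consumed before ring A closes, through conjugate addition of methoxide or of an internal enolate, or through retro-Claisen cleavage of the triketide. Lactone opening may also stall on the unreactive 4-oxido salt. The fallback runs the same pyrone-to-benzene recyclisation on a side chain without the enone and builds the cinnamoyl alkene afterwards by aldol condensation. It sets out from 4: dianion 9 is acylated with N-methoxy-N-methylacetamide to give 3-geranyl-4-hydroxy-6-(2-oxopropyl)-2-pyrone F1. Mg(OMe)2 in refluxing methanol should convert this into 1-(3-geranyl-2,4,6-trihydroxyphenyl)ethanone F2. TBSCl and imidazole then give 1-[4,6-bis(tert-butyldimethylsilyloxy)-3-geranyl-2-hydroxyphenyl]ethanone F3, and NaH with MOMCl gives 1-[4,6-bis(tert-butyldimethylsilyloxy)-3-geranyl-2-(methoxymethoxy)phenyl]ethanone F4. The lithium enolate of F4 (LiN(SiMe3)2, THF, −78 °C) adds to aldehyde 6 to give 1-[4,6-bis(tert-butyldimethylsilyloxy)-3-geranyl-2-(methoxymethoxy)phenyl]-3-[3,5-dimethoxy-4-(methoxymethoxy)phenyl]-3-hydroxypropan-1-one F5. Dehydration with MsCl and Et3N returns to the route at 14.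

Step 10. Discrimination between the enantiomers may be poor, or the reduction too slow to reach the needed conversion, because the ketone is deactivated by three oxygen donors including a free para hydroxyl. The fallback replaces the chemical resolution by a physical one: 16 is resolved by preparative chromatography on a polysaccharide chiral stationary phase, which gives 17 directly. The (2R) antipode is returned to 16 by brief K2CO3/MeOH treatment (opening to 15 and reclosure) and recycled.

Step 7. Site selectivity may be lost in the second silylation, or the free chalcone may close ring C under the base before it is silylated. The fallback gives up the protecting-group control and lets the ring closure choose. It sets out from 12: NaOAc in refluxing ethanol cyclises the chalcone, where the hydrogen bond of the geranyl-flanked hydroxyl to the carbonyl should favour attack by the other ortho hydroxyl. rac-6-Geranyl-5,7-dihydroxy-3',5'-dimethoxy-4'-(methoxymethoxy)flavanone F6 is separated from rac-8-geranyl-5,7-dihydroxy-3',5'-dimethoxy-4'-(methoxymethoxy)flavanone F8, which is re-equilibrated with base and recycled. The transfer-hydrogenation resolution of step 10 applied to F6 should leave (2S)-6-geranyl-5,7-dihydroxy-3',5'-dimethoxy-4'-(methoxymethoxy)flavanone F7 beside (2R,4R)-6-geranyl-3',5'-dimethoxy-4'-(methoxymethoxy)flavan-4,5,7-triol F9. Aqueous HCl in methanol on F7 comes back to the route at the target 18.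

Further compounds

F1 | step 6 | 3-geranyl-4-hydroxy-6-(2-oxopropyl)-2-pyrone | CC(=O)Cc1cc(O)c(C/C=C(\C)CCC=C(C)C)c(=O)o1
F2 | step 6 | 1-(3-geranyl-2,4,6-trihydroxyphenyl)ethanone | CC(=O)c1c(O)cc(O)c(C/C=C(\C)CCC=C(C)C)c1O
F3 | step 6 | 1-[4,6-bis(tert-butyldimethylsilyloxy)-3-geranyl-2-hydroxyphenyl]ethanone | CC(=O)c1c(O[Si](C)(C)C(C)(C)C)cc(O[Si](C)(C)C(C)(C)C)c(C/C=C(\C)CCC=C(C)C)c1O
F4 | step 6 | 1-[4,6-bis(tert-butyldimethylsilyloxy)-3-geranyl-2-(methoxymethoxy)phenyl]ethanone | CC(=O)c1c(O[Si](C)(C)C(C)(C)C)cc(O[Si](C)(C)C(C)(C)C)c(C/C=C(\C)CCC=C(C)C)c1OCOC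
F5 | step 6 | 1-[4,6-bis(tert-butyldimethylsilyloxy)-3-geranyl-2-(methoxymethoxy)phenyl]-3-[3,5-dimethoxy-4-(methoxymethoxy)phenyl]-3-hydroxypropan-1-one | COCOc1c(OC)cc(C(O)CC(=O)c2c(O[Si](C)(C)C(C)(C)C)cc(O[Si](C)(C)C(C)(C)C)c(C/C=C(\C)CCC=C(C)C)c2OCOC)cc1OC
F0 | step 10 | none | none
F6 | step 7 | rac-6-geranyl-5,7-dihydroxy-3',5'-dimethoxy-4'-(methoxymethoxy)flavanone | COc1cc(C2CC(=O)c3c(cc(O)c(C/C=C(\C)CCC=C(C)C)c3O)O2)cc(OC)c1OCOC
F7 | step 7 | (2S)-6-geranyl-5,7-dihydroxy-3',5'-dimethoxy-4'-(methoxymethoxy)flavanone | COc1cc([C@@H]2CC(=O)c3c(cc(O)c(C/C=C(\C)CCC=C(C)C)c3O)O2)cc(OC)c1OCOC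
F8 | step 7 | rac-8-geranyl-5,7-dihydroxy-3',5'-dimethoxy-4'-(methoxymethoxy)flavanone | COc1cc(C2CC(=O)c3c(O)cc(O)c(C/C=C(\C)CCC=C(C)C)c3O2)cc(OC)c1OCOC
F9 | step 7 | (2R,4R)-6-geranyl-3',5'-dimethoxy-4'-(methoxymethoxy)flavan-4,5,7-triol | COc1cc([C@H]2C[C@@H](O)c3c(cc(O)c(C/C=C(\C)CCC=C(C)C)c3O)O2)cc(OC)c1OCOC
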